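## Retrosynthetic overview

1. Feature: ring C (O1–C2–C3–C4, fused to ring A, aryl = ring B) and ring F (fused to ring D, aryl = ring E) carry the same trans pair of C2-aryl and C3-OH (2R,3S). All four stereocentres therefore trace back to the C2=C3 enol ether bonds of two flat 4H-chromenes, and they are set together by hydroboration–oxidation with a pinene-derived borane, followed by global debenzylation.
2. The bis(flav-2-ene) is cut at the biaryl bond ring B C6'–ring D C8 (Suzuki–Miyaura). This gives a ring B boronate (rings A, B, C) and an 8-bromoflavene (rings D, E, F).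
3. Each flavene comes from a salicylaldehyde and an acetophenone by Claisen–Schmidt condensation, conjugate reduction and cyclodehydration.
4. Ring order: the four benzene rings are bought. Rings C and F are closed in separate branches before the biaryl bond exists, because a free ring D phenol beside the ring B ketone would close a benzo[c]chromene ketal instead. No ring forms afterwards.
5. Both aldehydes come from 3,5-bis(benzyloxy)phenol and both ketones from 3,4-dihydroxyacetophenone.

Key step: step 13

Assumption: the ring B–ring D axis has three ortho substituents and no descriptor in the target, so it is treated as an equilibrating axis, and slowly interconverting rotamers of the bis-flavene, its diol and the target count as one compound.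

Remark: IpcBH2 is used as a stock THF solution, set free beforehand from its crystalline TMEDA adduct (series from (+)-α-pinene) with BF3·OEt2 and filtered.

## Route

Step 1
Reactants: 1 3,4-dihydroxyacetophenone
Product: 2 3,4-bis(benzyloxy)acetophenone
Conditions: BnBr, K2CO3, DMF, 60 °C
Reagents that add atoms: benzyl bromide, BrCc1ccccc1
Why: Williamson ether synthesis, in which both catechol oxygens are alkylated by SN2 on benzyl bromide while K2CO3 is too weak to enolise the methyl ketone to a harmful extent.

Step 2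
Reactants: 2 3,4-bis(benzyloxy)acetophenone
Product: 3 1-[4,5-bis(benzyloxy)-2-bromophenyl]ethanone
Conditions: NBS, MeCN, 0 °C to rt, dark
Reagents that add atoms: N-bromosuccinimide, O=C1CCC(=O)N1Br
Why: Electrophilic aromatic bromination under polar, non-radical conditions should hit the carbon para to the 3-benzyloxy group, whose lone pair is not drained by the para carbonyl, as in the familiar 6-bromination of 3,4-dialkoxyaryl carbonyl compounds, and not the ketone α-carbon or a benzylic CH2.

Step 3
Reactants: 4 3,5-bis(benzyloxy)phenol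
Product: 5 4,6-bis(benzyloxy)-2-hydroxybenzaldehyde
Conditions: MgCl2, Et3N, (CH2O)n, MeCN, reflux; then 1 M HCl
Reagents that add atoms: paraformaldehyde (formaldehyde unit), C=O
Why: Magnesium-mediated ortho-formylation (Casnati–Skattebøl reaction), in which the magnesium phenoxide delivers formaldehyde only to a carbon ortho to the free OH, the two ortho carbons are equivalent, and a second formaldehyde oxidises the benzylic alkoxide to the aldehyde.

Step 4
Reactants: 3 1-[4,5-bis(benzyloxy)-2-bromophenyl]ethanone; 5 4,6-bis(benzyloxy)-2-hydroxybenzaldehyde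
Product: 6 (E)-3-[2,4-bis(benzyloxy)-6-hydroxyphenyl]-1-[4,5-bis(benzyloxy)-2-bromophenyl]prop-2-en-1-one
Conditions: KOH, EtOH/THF/H2O, rt to 40 °C; then AcOH
Reagents that add atoms: none
Why: Claisen–Schmidt condensation, in which the methyl ketone enolate adds to the non-enolisable aldehyde and E1cB loss of water gives the E-enone, with the phenol carried as its phenoxide as in the standard preparation of 2-hydroxychalcones from salicylaldehydes.

Step 5
Reactants: 6 (E)-3-[2,4-bis(benzyloxy)-6-hydroxyphenyl]-1-[4,5-bis(benzyloxy)-2-bromophenyl]prop-2-en-1-one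
Product: 7 3-[2,4-bis(benzyloxy)-6-hydroxyphenyl]-1-[4,5-bis(benzyloxy)-2-bromophenyl]propan-1-one
Conditions: [(Ph3P)CuH]6 (cat.), (EtO)2MeSiH (excess), toluene, rt; then aq NH4Cl
Reagents that add atoms: none
Why: Copper hydride conjugate reduction, in which the soft Cu–H adds 1,4 to the enone only, so the aryl bromide, the benzyl ethers and the new aryl ketone stay intact, and any silyl ether formed on the phenol is hydrolysed on work-up.

Step 6
Reactants: 7 3-[2,4-bis(benzyloxy)-6-hydroxyphenyl]-1-[4,5-bis(benzyloxy)-2-bromophenyl]propan-1-one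
Product: 8 5,7-bis(benzyloxy)-2-[4,5-bis(benzyloxy)-2-bromophenyl]-4H-chromene
Conditions: PPTS (cat.), toluene, reflux, Dean–Stark, Ar; then Et3N, filtration through basic Al2O3
Reagents that add atoms: none
Why: Acid-catalysed cyclodehydration, a known entry to flav-2-enes, in which the phenol adds to the ketone (6-exo-trig hemiketal), the aryl-stabilised oxocarbenium ion loses a C3 proton, and azeotropic water removal drives closure of ring C as the conjugated enol ether.

Step 7
Reactants: 8 5,7-bis(benzyloxy)-2-[4,5-bis(benzyloxy)-2-bromophenyl]-4H-chromene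
Product: 9 5,7-bis(benzyloxy)-2-[4,5-bis(benzyloxy)-2-(4,4,5,5-tetramethyl-1,3,2-dioxaborolan-2-yl)phenyl]-4H-chromene
Conditions: B2pin2, PdCl2(dppf) (cat.), KOAc, 1,4-dioxane, 90 °C
Reagents that add atoms: bis(pinacolato)diboron, CC1(C)OB(OC1(C)C)B1OC(C)(C)C(C)(C)O1
Why: Miyaura borylation runs under mildly basic conditions that leave the acid-labile enol ether alone, and boron is put on ring B because a 2,6-dialkoxyaryl boronate on ring D would protodeboronate easily.

Step 8
Reactants: 5 4,6-bis(benzyloxy)-2-hydroxybenzaldehyde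
Product: 10 4,6-bis(benzyloxy)-3-bromo-2-hydroxybenzaldehyde
Conditions: NBS (1 equiv), CH2Cl2, −20 °C to 0 °C
Reagents that add atoms: N-bromosuccinimide, O=C1CCC(=O)N1Br
Why: Electrophilic aromatic bromination should prefer C3, flanked by the small chelated OH and one benzyloxy group, over C5 between two benzyloxy groups, in line with the known 3-halogenation of 2-hydroxy-4,6-dialkoxyaryl carbonyl compounds and the C8 bromination of perbenzylated flavan-3-ols.

Step 9
Reactants: 10 4,6-bis(benzyloxy)-3-bromo-2-hydroxybenzaldehyde; 2 3,4-bis(benzyloxy)acetophenone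
Product: 11 (E)-3-[4,6-bis(benzyloxy)-3-bromo-2-hydroxyphenyl]-1-[3,4-bis(benzyloxy)phenyl]prop-2-en-1-one
Conditions: KOH, EtOH/THF/H2O, rt to 40 °C; then AcOH
Reagents that add atoms: none
Why: Claisen–Schmidt condensation as in step 4, giving the E-enone by E1cB dehydration, with the aryl bromide inert to aqueous alcoholic KOH.

Step 10
Reactants: 11 (E)-3-[4,6-bis(benzyloxy)-3-bromo-2-hydroxyphenyl]-1-[3,4-bis(benzyloxy)phenyl]prop-2-en-1-one
Product: 12 3-[4,6-bis(benzyloxy)-3-bromo-2-hydroxyphenyl]-1-[3,4-bis(benzyloxy)phenyl]propan-1-one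
Conditions: [(Ph3P)CuH]6 (cat.), (EtO)2MeSiH (excess), toluene, rt; then aq NH4Cl
Reagents that add atoms: none
Why: Copper hydride conjugate reduction as in step 5, selective for the enone C=C over the aryl bromide, the benzyl ethers and the aryl ketone.

Step 11
Reactants: 12 3-[4,6-bis(benzyloxy)-3-bromo-2-hydroxyphenyl]-1-[3,4-bis(benzyloxy)phenyl]propan-1-one
Product: 13 5,7-bis(benzyloxy)-2-[3,4-bis(benzyloxy)phenyl]-8-bromo-4H-chromene
Conditions: PPTS (cat.), toluene, reflux, Dean–Stark, Ar; then Et3N, filtration through basic Al2O3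
Reagents that add atoms: none
Why: Acid-catalysed cyclodehydration as in step 6 closes ring F (6-exo-trig hemiketal, then loss of water from the oxocarbenium ion), and bromine was chosen over iodine because it resists acid-induced ipso-protonation on the electron-rich ring D.

Step 12
Reactants: 9 5,7-bis(benzyloxy)-2-[4,5-bis(benzyloxy)-2-(4,4,5,5-tetramethyl-1,3,2-dioxaborolan-2-yl)phenyl]-4H-chromene; 13 5,7-bis(benzyloxy)-2-[3,4-bis(benzyloxy)phenyl]-8-bromo-4H-chromene
Product: 14 octa-O-benzyl bis(flav-2-ene), 5,7-bis(benzyloxy)-2-{4,5-bis(benzyloxy)-2-[5,7-bis(benzyloxy)-2-(3,4-bis(benzyloxy)phenyl)-4H-chromen-8-yl]phenyl}-4H-chromene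
Conditions: Pd(OAc)2 (cat.), SPhos, K3PO4, toluene/H2O, 90 °C, Ar
Reagents that add atoms: none
Why: Suzuki–Miyaura coupling, in which the bulky electron-rich biarylphosphine lets zerovalent palladium insert into the hindered electron-rich C8–Br bond and promotes reductive elimination to a biaryl with three ortho substituents, while both partners carry only ethers and enol ethers that are inert to aqueous base.

Step 13
Reactants: 14 octa-O-benzyl bis(flav-2-ene)
Product: 16 (2R,3S,2''R,3''S)-octa-O-benzyl ether of the target, via bis(isopinocampheylboryl) adduct 15 (not isolated)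
Conditions: IpcBH2 [from (+)-α-pinene, 4 equiv], THF, −25 °C to 0 °C; then NaOH, H2O2, 0 °C to rt
Reagents that add atoms: monoisopinocampheylborane from (+)-α-pinene, C[C@H]1[C@H](B)C[C@@H]2C[C@H]1C2(C)C (its boron and terpene carbons stay in 15 only); hydrogen peroxide, OO
Why: Proposed new method: one B–H bond of IpcBH2 adds across each C2=C3 enol ether bond through a concerted four-centre transition state, with boron going to the electron-rich C3 (β to the ring oxygen, remote from the aryl group) and hydrogen to C2 on the same face, and alkaline H2O2 then exchanges boron for oxygen by a 1,2-shift with retention. The closest known reactions are the asymmetric hydroboration of 1-arylcycloalkenes with this borane and the racemic BH3 hydroboration–oxidation of flav-2-enes to 2,3-trans-flavan-3-ols, and what is new is their combination on a 2-aryl-4H-chromene. No ring is closed, because rings C and F enter as intact 4H-chromenes, which also keeps the ring D oxygen from competing for the ring B benzylic carbon. C3 of ring C and C3 of ring F (both S) are fixed by the alkene face that the pinene-derived borane selects, and C2 of each ring (both R) follows from syn addition, so aryl and hydroxyl end trans; mapping the (1S,2R)-trans-2-arylcycloalkanols known from the (+)-α-pinene reagent onto the flavan skeleton predicts 2R,3S. The step needs regioselectivity (secured by the matching enol ether and styrene polarisation), face selectivity at two remote alkenes that react independently (a wrong event at either one ends in a separable diastereomer, which raises the enantiomeric purity of the main isomer statistically), and survival of the β-aryloxyborane (secured by low temperature and prompt oxidation).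

Step 14
Reactants: 16 (2R,3S,2''R,3''S)-octa-O-benzyl ether of the target
Product: 17 target CNP0353739.1
Conditions: H2 (1 atm), Pd(OH)2/C, THF/MeOH, rt, then filtration and freeze-drying under Ar
Reagents that add atoms: none
Why: Catalytic hydrogenolysis of the eight aryl benzyl ethers under neutral conditions is the standard deprotection of benzylated flavan-3-ols and touches neither the four stereocentres nor, at short contact time, the C2–O1 bonds.

## Compound list

1 | 3,4-dihydroxyacetophenone | CC(=O)c1ccc(O)c(O)c1 | starting material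
2 | 3,4-bis(benzyloxy)acetophenone | CC(=O)c1ccc(OCc9ccccc9)c(OCc9ccccc9)c1 | intermediate
3 | 1-[4,5-bis(benzyloxy)-2-bromophenyl]ethanone | CC(=O)c1cc(OCc9ccccc9)c(OCc9ccccc9)cc1Br | intermediate
4 | 3,5-bis(benzyloxy)phenol | Oc1cc(OCc9ccccc9)cc(OCc9ccccc9)c1 | starting material
5 | 4,6-bis(benzyloxy)-2-hydroxybenzaldehyde | O=Cc1c(O)cc(OCc9ccccc9)cc1OCc9ccccc9 | intermediate
6 | (E)-3-[2,4-bis(benzyloxy)-6-hydroxyphenyl]-1-[4,5-bis(benzyloxy)-2-bromophenyl]prop-2-en-1-one | Oc1cc(OCc9ccccc9)cc(OCc9ccccc9)c1/C=C/C(=O)c1cc(OCc9ccccc9)c(OCc9ccccc9)cc1Br | intermediate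
7 | 3-[2,4-bis(benzyloxy)-6-hydroxyphenyl]-1-[4,5-bis(benzyloxy)-2-bromophenyl]propan-1-one | Oc1cc(OCc9ccccc9)cc(OCc9ccccc9)c1CCC(=O)c1cc(OCc9ccccc9)c(OCc9ccccc9)cc1Br | intermediate
8 | 5,7-bis(benzyloxy)-2-[4,5-bis(benzyloxy)-2-bromophenyl]-4H-chromene (rings A, B, C) | Brc1cc(OCc9ccccc9)c(OCc9ccccc9)cc1C1=CCc2c(O1)cc(OCc9ccccc9)cc2OCc9ccccc9 | intermediate
9 | 5,7-bis(benzyloxy)-2-[4,5-bis(benzyloxy)-2-(4,4,5,5-tetramethyl-1,3,2-dioxaborolan-2-yl)phenyl]-4H-chromene | CC1(C)OB(OC1(C)C)c1cc(OCc9ccccc9)c(OCc9ccccc9)cc1C1=CCc2c(O1)cc(OCc9ccccc9)cc2OCc9ccccc9 | intermediate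
10 | 4,6-bis(benzyloxy)-3-bromo-2-hydroxybenzaldehyde | O=Cc1c(O)c(Br)c(OCc9ccccc9)cc1OCc9ccccc9 | intermediate
11 | (E)-3-[4,6-bis(benzyloxy)-3-bromo-2-hydroxyphenyl]-1-[3,4-bis(benzyloxy)phenyl]prop-2-en-1-one | O=C(/C=C/c1c(O)c(Br)c(OCc9ccccc9)cc1OCc9ccccc9)c1ccc(OCc9ccccc9)c(OCc9ccccc9)c1 | intermediate
12 | 3-[4,6-bis(benzyloxy)-3-bromo-2-hydroxyphenyl]-1-[3,4-bis(benzyloxy)phenyl]propan-1-one | O=C(CCc1c(O)c(Br)c(OCc9ccccc9)cc1OCc9ccccc9)c1ccc(OCc9ccccc9)c(OCc9ccccc9)c1 | intermediate
13 | 5,7-bis(benzyloxy)-2-[3,4-bis(benzyloxy)phenyl]-8-bromo-4H-chromene (rings D, E, F) | Brc1c(OCc9ccccc9)cc(OCc9ccccc9)c2c1OC(c1ccc(OCc9ccccc9)c(OCc9ccccc9)c1)=CC2 | intermediate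
14 | octa-O-benzyl bis(flav-2-ene), ring B C6' bonded to ring D C8, no stereocentre | c9ccccc9COc1cc(OCc9ccccc9)c2c(c1)OC(c1cc(OCc9ccccc9)c(OCc9ccccc9)cc1-c1c(OCc9ccccc9)cc(OCc9ccccc9)c3c1OC(c1ccc(OCc9ccccc9)c(OCc9ccccc9)c1)=CC3)=CC2 | intermediate
15 | bis(isopinocampheylboryl) adduct, one B(H)Ipc group on C3 of ring C and one on C3 of ring F, each trans to the C2 aryl group | c9ccccc9COc1cc(OCc9ccccc9)c2c(c1)O[C@H](c1cc(OCc9ccccc9)c(OCc9ccccc9)cc1-c1c(OCc9ccccc9)cc(OCc9ccccc9)c3c1O[C@H](c1ccc(OCc9ccccc9)c(OCc9ccccc9)c1)[C@@H]([BH][C@@H]4C[C@@H]5C[C@@H](C5(C)C)[C@H]4C)C3)[C@@H]([BH][C@@H]4C[C@@H]5C[C@@H](C5(C)C)[C@H]4C)C2 | intermediate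
16 | octa-O-benzyl ether of the target, 2R,3S in ring C and 2R,3S in ring F | c9ccccc9COc1cc(OCc9ccccc9)c2c(c1)O[C@H](c1cc(OCc9ccccc9)c(OCc9ccccc9)cc1-c1c(OCc9ccccc9)cc(OCc9ccccc9)c3c1O[C@H](c1ccc(OCc9ccccc9)c(OCc9ccccc9)c1)[C@@H](O)C3)[C@@H](O)C2 | intermediate
17 | CNP0353739.1, two (2R,3S)-flavan-3-ol units joined C6'–C8 | Oc1cc(O)c2c(c1)O[C@H](c1cc(O)c(O)cc1-c1c(O)cc(O)c3c1O[C@H](c1ccc(O)c(O)c1)[C@@H](O)C3)[C@@H](O)C2 | target

## Step count and risks

Total step count: 14. Longest linear sequence: 9 steps (1, 2, 4, 5, 6, 7, 12, 13, 14).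

**Step 13 (key step).**
- What may go wrong:
  - Addition at the ring C alkene, which sits beside the ortho aryl group, may stall or show poor facial selectivity.
  - The reagent may lose α-pinene, which opens an achiral borane background reaction.
  - The C3 borane may undergo β-elimination with opening of the pyran ring.
- If only the sense of induction is opposite to the prediction, the reagent from (−)-α-pinene is used instead.
- The fallback sets out from 14 and comes back at 16, replacing reagent control by the known racemic reaction plus resolution. BH3·THF at 0 °C followed by NaOH/H2O2 should give the mixture of 2,3-trans stereoisomers of the octabenzyl diol F1. Esterification with (1S)-camphanoyl chloride (DMAP, pyridine) turns it into diastereomeric esters. From these the bis[(1S)-camphanate] of the (2R,3S,2''R,3''S) isomer F2 is separated by chromatography and crystallisation. K2CO3 in MeOH/THF then returns 16.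

**Step 12.**
- What may go wrong: transmetalation between two bulky partners may be slow, so that protodeboronation of the ring B boronate and hydrodebromination of ring D overtake coupling.
- The fallback sets out from 3 and 13 and comes back at 14, giving up the convergent union for a small coupling partner and a late closure of ring C.
  - Bromide 3 is borylated (B2pin2, PdCl2(dppf), KOAc) to 1-[4,5-bis(benzyloxy)-2-(4,4,5,5-tetramethyl-1,3,2-dioxaborolan-2-yl)phenyl]ethanone F3, which can be used in excess.
  - Suzuki–Miyaura coupling of F3 with 13 should give the 8-(2-acetylaryl)flavene F4.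
  - Claisen–Schmidt condensation with aldehyde 5 gives the chalcone F5, and copper hydride reduction gives the dihydrochalcone F6.
  - PPTS cyclodehydration then gives 14. The ring D oxygen is already locked in ring F, so it cannot add to the ring B ketone.

**Step 11 (the same holds for step 6).**
- What may go wrong: the enol ether may react further under acid. The possible processes are reprotonation at C3, hydride disproportionation into flavylium ion and flavan, Friedel–Crafts attack by the electron-rich rings, and air oxidation.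
- The fallback sets out from 11 and comes back at 13. It closes the ring at the flavylium oxidation level and adjusts the level afterwards, which skips step 10. HBF4·OEt2 in AcOH at rt converts the 2-hydroxychalcone, by E/Z isomerisation, hemiketal formation and loss of water, into 5,7-bis(benzyloxy)-2-[3,4-bis(benzyloxy)phenyl]-8-bromoflavylium tetrafluoroborate F7, which is precipitated with Et2O after a short exposure. LiAlH4 in THF at low temperature then delivers hydride to C4, the known way from flavylium salts to flav-2-enes, to give 13.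

## Further compounds

F1 | step 13 | mixture of the 2,3-trans stereoisomers of the octabenzyl diol | c9ccccc9COc1cc(OCc9ccccc9)c2c(c1)OC(c1cc(OCc9ccccc9)c(OCc9ccccc9)cc1-c1c(OCc9ccccc9)cc(OCc9ccccc9)c3c1OC(c1ccc(OCc9ccccc9)c(OCc9ccccc9)c1)C(O)C3)C(O)C2
F2 | step 13 | bis[(1S)-camphanate] of 16 | c9ccccc9COc1cc(OCc9ccccc9)c2c(c1)O[C@H](c1cc(OCc9ccccc9)c(OCc9ccccc9)cc1-c1c(OCc9ccccc9)cc(OCc9ccccc9)c3c1O[C@H](c1ccc(OCc9ccccc9)c(OCc9ccccc9)c1)[C@@H](OC(=O)[C@@]45CC[C@@](C)(C(=O)O4)C5(C)C)C3)[C@@H](OC(=O)[C@@]45CC[C@@](C)(C(=O)O4)C5(C)C)C2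
F3 | step 12 | 1-[4,5-bis(benzyloxy)-2-(4,4,5,5-tetramethyl-1,3,2-dioxaborolan-2-yl)phenyl]ethanone | CC(=O)c1cc(OCc9ccccc9)c(OCc9ccccc9)cc1B2OC(C)(C)C(C)(C)O2
F4 | step 12 | 1-{4,5-bis(benzyloxy)-2-[5,7-bis(benzyloxy)-2-(3,4-bis(benzyloxy)phenyl)-4H-chromen-8-yl]phenyl}ethanone | CC(=O)c1cc(OCc9ccccc9)c(OCc9ccccc9)cc1-c1c(OCc9ccccc9)cc(OCc9ccccc9)c2c1OC(c1ccc(OCc9ccccc9)c(OCc9ccccc9)c1)=CC2
F5 | step 12 | (E)-chalcone from F4 and 5 | Oc1cc(OCc9ccccc9)cc(OCc9ccccc9)c1/C=C/C(=O)c1cc(OCc9ccccc9)c(OCc9ccccc9)cc1-c1c(OCc9ccccc9)cc(OCc9ccccc9)c2c1OC(c1ccc(OCc9ccccc9)c(OCc9ccccc9)c1)=CC2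
F6 | step 12 | dihydrochalcone from F5 | Oc1cc(OCc9ccccc9)cc(OCc9ccccc9)c1CCC(=O)c1cc(OCc9ccccc9)c(OCc9ccccc9)cc1-c1c(OCc9ccccc9)cc(OCc9ccccc9)c2c1OC(c1ccc(OCc9ccccc9)c(OCc9ccccc9)c1)=CC2
F7 | step 11 | 5,7-bis(benzyloxy)-2-[3,4-bis(benzyloxy)phenyl]-8-bromoflavylium tetrafluoroborate | Brc1c(OCc9ccccc9)cc(OCc9ccccc9)c2ccc(-c3ccc(OCc9ccccc9)c(OCc9ccccc9)c3)[o+]c12.F[B-](F)(F)F
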